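The data were computed on assumed constants; noise was put on by code.

Monday's flask cannot be a plain second-order step. Such a step slows as Sub and Rea fall, yet Monday's run made 4.7% in its first minute and more, 9.1 percentage points, in its third. Two chemists explain this delay (an induction period) differently.

| setting | Friday's | Monday's | Sunday's | Saturday's | beta | eta | gamma | zeta |
|---|---|---|---|---|---|---|---|---|
| Sub | 0.038 M | 0.025 M | 0.057 M | 0.038 M | 0.038 M | 0.038 M | 0.038 M | 0.038 M (fed, over 9.60 min) |
| Rea | 0.038 M | 0.038 M | 0.038 M | 0.019 M | 0.0380 M (fed, over 9.60 min) | 0.0380 M | 0.0380 M | 0.0380 M |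
| remark | run made earlier | run made earlier | run made earlier | run made earlier | all but Rea at the start; Rea goes in evenly over 9.60 min, the run ends at 12 min | a single well-mixed tank run continuously and read at steady state, 12 min in it on average | a closed flask charged with all of it at once and left for 12 min | a stirred flask in which Sub is dosed at a steady rate over 9.60 min without added volume, worked up at 12 min |
| time |  |  |  |  | 12 min |  | 12 min | 12 min |

- Friday's (time / min: Tsp3 / %): 2.50: 13.2; 5.00: 31.8; 8.00: 49.7; 10.0: 58.2; 12.0: 63.8
- Monday's (time / min: Tsp3 / %): 1.00: 4.7; 2.00: 10.1; 3.00: 19.2; 6.00: 43.4; 12.0: 72.9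
- Sunday's (time / min: Tsp3 / %): 2.50: 13.3; 5.00: 27.3; 8.00: 39.6; 10.0: 43.5; 12.0: 47.5
- Saturday's (time / min: Tsp3 / %): 1.00: 1.4; 2.00: 6.5; 3.00: 9.2; 6.00: 21.0; 12.0: 33.6

(scatter of a reading: 1 percentage point)

- the stated concentrations are those of everything mixed, before any reaction; amounts are the same in each set-up
- the feed brings no volume worth counting
- the earlier runs were made in a closed, stirred flask

- order of the set-ups by the amount of Tsp3 at the outlet or at the end, in percent of the Sub put in, highest first (beta / eta / gamma / zeta)
- amount of Tsp3 at the outlet or at the end, in percent of the Sub put in, beta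
- amount of Tsp3 at the outlet or at the end, in percent of the Sub put in, eta
- amount of Tsp3 at the outlet or at the end, in percent of the Sub put in, gamma
- amount of Tsp3 at the outlet or at the end, in percent of the Sub put in, zeta

The first chemist keeps a rate law in the concentrations and says Sub holds the step back. At the last reading, Monday gives 72.9%, Friday 63.8% and Sunday 47.5%, so the percentage is lower as Sub is higher. On this view, low Sub during a dosing wins back part of the lost time.

The second chemist says the delay is a wait. Something stands between the reaction and Tsp3, so a dose counts by how long it has been in. Define the mean age θ as the average time the dosed charge has spent in the flask at the end: θ = 7.20 min, the dosed cousin of a mean residence time. It holds for Rea in beta and for Sub in zeta, since each goes in evenly.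

In Friday's run every part of the charge has an age equal to the time, so Friday's curve is product against age. Read between its neighbouring points at θ, it gives 44.9%, with the readings' scatter.

I take the second side and commit to that figure for both dosed flasks. I put zeta slightly above beta, because its Sub stays low and Monday's lower Sub read higher at the last reading than Sunday's. Gamma is Friday's recipe, so it stays near 63.8%. Eta's tank has a mean stay of 12 min, but 63.2% of its outflow is younger than that. Its Sub and Rea also stand at outlet level, so I place it last, without a figure.

The forecast, from the first chemist's side, gives gamma > zeta > beta > eta, with beta 49%, eta 47%, gamma 64% and zeta 55%, and its ground is "High Sub therefore inhibits".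

The flask gives gamma > zeta > beta > eta: gamma 63.2%, zeta 43.0%, beta 39.8%, eta 37.1%.

    Sub + Tsp3 → Ofp (k = 0.0210 M⁻¹ s⁻¹)
    Tsp2 → Tsp3 (k = 0.00310 s⁻¹)
    Sub + Rea → Tsp2 (k = 0.240 M⁻¹ s⁻¹)
    Sub → Tsp (k = 5.10 × 10⁻⁴ s⁻¹)
    Tsp4 ⇌ Tsp5 (K = 0.760, k = 5.00 × 10⁻⁴ s⁻¹)
    Rea + Tsp → Tsp4 (k = 0.00800 M⁻¹ s⁻¹)

The age reading stands 1.9 points above zeta and 5.1 points above beta. The first view keeps its ground in gamma, a flask charged at once like the runs it was read from. Tsp2 has a half-life of 3.7 min by its step to Tsp3 alone, longer than the 1.3 min of Sub by its step with Rea alone, as charged in gamma. Beta's mean age 7.20 min is 1.95 of those Tsp2 half-lives, and at the end of beta Tsp2 stands at 24.0% of the Sub charged.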